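A small charge of initiator, 6.0 mM in the east flask, has to carry 2.0 M of starting material through a chain.

| flask | starting material | coupling partner | initiator | time |
|---|---|---|---|---|
| east | 2.0 M | 2.40 M | 6.0 mM | 50 min |
| north | 2.0 M | 2.40 M | 20 mM | 50 min |
| south-east | 2.0 M | 2.40 M | 60 mM | 50 min |
| north-west | 2.0 M | 2.40 M | 200 mM | 50 min |
| south | 2.0 M | 2.40 M | 500 mM | 50 min |

    initiator → 2 initiating radical (k1 = 2.8 × 10⁻⁴ s⁻¹)
    starting material + initiating radical → capped initiator + first chain carrier (k2 = 39000 L mol⁻¹ s⁻¹)
    coupling partner + first chain carrier → target + second chain carrier (k3 = 1700 L mol⁻¹ s⁻¹)
    starting material + second chain carrier → by-product + first chain carrier (k4 = 3200 L mol⁻¹ s⁻¹)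
    first chain carrier → ended carrier (k5 = 30 s⁻¹)
    2 first chain carrier → ended chains (k6 = 7 × 10⁷ L mol⁻¹ s⁻¹)
    target ⇌ isomer of the product (K7 = 3.6, k7 = 2.5 × 10⁻⁴ s⁻¹)
    crystals ⇌ by-product, rate k8*(cs8 - [by-product]) while solid is left; crystals form when [by-product] > cs8 (cs8 = 1.0 M, k8 = 0.030 s⁻¹)

- percentages count the starting material that a species holds: one ended chains counts as two
- by-product is meant together with its crystals
- two of one species on the left: rate k times its square, two consumed each time
- solid, in amounts per volume of the solution: crystals
- "hardly changes" means that all values lie within two and a half points (for a concentration: within two and a half percent of the largest)
- run time (east): 50 min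

- amount of target at the end, in percent of the starting material charged for east, north, south-east, north-west, south, in this order
- how that number moves from the first to the last of them (rises all the way / falls, then rises / falls all the way / hardly changes / rises, then falls)

**Counting turnovers.** A turn takes the first chain carrier through the coupling partner and back through the starting material. It spends one of each and gives one target and one by-product. An initiating radical that meets starting material opens one chain, and at the start of east these radicals arrive at 0.202 mM min⁻¹. If the first chain carrier is ended as fast as it is made, each carrier in east faces a loss of 41.4 s⁻¹, the single end and the paired end taken together. At the charge of coupling partner it goes on at 4080 s⁻¹. For the start of east the ratio stands at 98.6: going on over being ended is the turnovers per chain, the kinetic chain length.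

**First way.** By 50 min, 56.8% of the initiator has broken, which gives 6.82 mM of chains in east. Multiplied by the turnovers per chain, this makes 0.673 M turned over, or 33.6% of the starting material charged.

**Second way.** The same balance puts [first chain carrier] at 8.12 × 10⁻⁸ M in east. The rate of going on, held for the run, then gives 0.994 M in east. The two ways part, the second giving more than the first. The second way cheats, because it keeps the initiator at its charge although the half-life of the initiator, 41 min, is shorter than the run. The first way counts the radicals made over the run, so this reckoning commits to the first figure. That figure is target and isomer of the product together, and target is a part of it, because their relaxation half-life of 36.2 min is also shorter than the run.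

**Enough chains.** Using up the charge in east takes 293 turnovers per chain, more than the chain offers, so east should end with starting material left. At the start of south-east the loss rises to 85.2 s⁻¹, and the chain shortens to 47.9 turnovers. The need, however, falls to 29.3, below the offer. This reckoning therefore expects target to rise as far as south-east, and it gives no figure beyond that flask.

**The forecast.** It gives 21.3%, 42.5%, 60.5%, 53% and 50%, so that the row rises, then falls. Its grounds: “target rises until the starting material, the limiting reagent, is just used up at about 60 mM”. Its east figure is for target, whereas the reckoning above gave the sum with the isomer of the product.

**The flask.** The row reads 21.3%, 42.5%, 61.2%, 53.3% and 49.7%, so it rises, then falls. East keeps 68.5% of its starting material at 50.0 min. The by-product of east over its capped initiator reads 91.4 turnovers per chain over the run, beside the 98.6 reckoned for its start. In south-east, where the 47.9 turnovers reckoned for the start stood above the 29.3 needed, starting material stands at 1.64% at 50.0 min.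

The constants used here were chosen freely, and the outcome is calculated.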